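Everything rests on disconnecting pyran ring D from aryl ring B at both ring-fusion atoms, C4′–O and C3′–C4″. The key step exploits the resorcinol pattern of ring B: the C2′ oxygen, next to C3′ and meta to C4′, polarises an aryne (C3′≡C4′) so that the carbonyl oxygen of 3-methylbut-2-enal bonds to C4′ and its carbon to C3′; the benzoxete opens to an o-quinone methide that closes ring D by oxa-6π electrocyclisation. The precursor is a simple silylaryl triflate plus the enal. The chromene is then lithiated and homologated to an arylacetic acid; Evans alkylation sets C3 (R), palladium-catalysed etherification closes ring C, and C8 prenylation and MOM removal finish.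

Key step: step 3

Remark: rings A and C are the benzene and dihydropyran rings of the chroman, ring B is the aryl group on C3 (primed locants), ring D is its fused 2,2-dimethyl-2H-pyran (O1″, C2″, C3″, C4″); compounds 1, 6, 15, 18 and 26 are assumed to be commercial.

Step 1
Reactants: 1 2-bromobenzene-1,3-diol
Product: 2 2-bromo-3-(methoxymethoxy)phenol
Conditions: MOMCl (1.0 equiv), i-Pr2NEt, CH2Cl2, 0 °C to rt
Reagents that add atoms: chloromethyl methyl ether (MOMCl) COCCl
Why: Williamson-type O-alkylation of one of the two equivalent phenols should give the mono-acetal, which is separated by chromatography from recyclable diol and bis-ether.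

Step 2
Reactants: 2 2-bromo-3-(methoxymethoxy)phenol
Product: 5 3-(methoxymethoxy)-2-(trimethylsilyl)phenyl trifluoromethanesulfonate, via aryl silyl ether 3 (not isolated), via lithium 2-silylphenolate 4 (not isolated)
Conditions: (Me3Si)2NH, THF, 70 °C, then evaporation; n-BuLi, THF, −100 to −80 °C; Tf2O, −100 °C to rt
Reagents that add atoms: hexamethyldisilazane C[Si](C)(C)N[Si](C)(C)C; trifluoromethanesulfonic anhydride O=S(=O)(C(F)(F)F)OS(=O)(=O)C(F)(F)F
Why: O-silylation, bromine–lithium exchange and anionic 1,3 O-to-C silyl shift (retro-Brook rearrangement) should place the silyl group on the carbon between the two oxygens, and triflation of the phenolate completes a Kobayashi aryne precursor.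

Step 3
Reactants: 5 3-(methoxymethoxy)-2-(trimethylsilyl)phenyl trifluoromethanesulfonate; 6 3-methylbut-2-enal
Product: 10 5-(methoxymethoxy)-2,2-dimethyl-2H-chromene, via aryne 7 (not isolated), via benzoxete 8 (not isolated), via o-quinone methide 9 (not isolated)
Conditions: CsF (3 equiv), MeCN, rt, slow addition of 5 to 6 (5 equiv)
Reagents that add atoms: none
Why: Fluoride-induced 1,2-elimination of 5 releases aryne 7, whose C3′≡C4′ bond is distorted by the inductively withdrawing C2′ acetal oxygen, so the carbonyl oxygen of 6 attacks the distal C4′ and the developing C3′ anion collapses onto the carbonyl carbon; this stepwise formal (2+2) cycloaddition closes the four-membered ring of benzoxete 8 and creates the aryl C4′–O bond. Thermal 4π electrocyclic opening of 8 gives o-quinone methide 9, which closes ring D by a disrotatory oxa-6π electrocyclisation (O to C2″), so that one operation assembles the complete 2,2-dimethyl-2H-pyran on ring B. The closest known reaction type is the annulation of arynes with α,β-unsaturated aldehydes to 2H-chromenes, with the regiochemistry known from C=O insertions of 3-alkoxyarynes. No stereocenter is formed. The step needs regioselectivity (oxygen at C4′, carbon at C3′), secured by the C2′ oxygen through aryne distortion, and chemoselectivity for carbonyl addition and 6π closure over ene reaction or capture of 9 by a second aryne, secured by excess enal, slow aryne release and the C2′ substituent, which turns the dienyl chain of 9 toward the carbonyl oxygen.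

Step 4
Reactants: 10 5-(methoxymethoxy)-2,2-dimethyl-2H-chromene
Product: 12 2-[5-(methoxymethoxy)-2,2-dimethyl-2H-chromen-6-yl]ethan-1-ol, via aryllithium 11 (not isolated)
Conditions: n-BuLi, TMEDA, THF, 0 °C; ethylene oxide, −78 °C to rt; aq. NH4Cl
Reagents that add atoms: ethylene oxide C1CO1
Why: Directed ortho-metalation by the MOM ether should remove the only hydrogen ortho to it (C6 of the chromene, the future C1′), and the aryllithium opens ethylene oxide by SN2 attack.

Step 5
Reactants: 12 2-[5-(methoxymethoxy)-2,2-dimethyl-2H-chromen-6-yl]ethan-1-ol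
Product: 14 2-[5-(methoxymethoxy)-2,2-dimethyl-2H-chromen-6-yl]acetic acid, via arylacetaldehyde 13 (not isolated)
Conditions: TEMPO (20 mol %), PhI(OAc)2 (2.2 equiv), MeCN/H2O 1:1, rt
Reagents that add atoms: water O
Why: Oxoammonium-catalysed (TEMPO) oxidation in aqueous acetonitrile should take the primary alcohol through the aldehyde hydrate to the acid without touching the acetal or the chromene double bond.

Step 6
Reactants: 14 2-[5-(methoxymethoxy)-2,2-dimethyl-2H-chromen-6-yl]acetic acid; 15 (4R)-4-benzyl-1,3-oxazolidin-2-one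
Product: 17 (4R)-4-benzyl-3-{2-[5-(methoxymethoxy)-2,2-dimethyl-2H-chromen-6-yl]acetyl}-1,3-oxazolidin-2-one, via mixed pivalic anhydride 16 (not isolated)
Conditions: PivCl, Et3N, THF, −20 °C; then LiCl, 15, −20 °C to rt
Reagents that add atoms: none
Why: Mixed-anhydride activation followed by LiCl-assisted N-acylation (Evans auxiliary attachment) should give the imide under conditions mild enough for the acetal.

Step 7
Reactants: 18 2-bromo-4-hydroxybenzaldehyde
Product: 19 2-bromo-4-(methoxymethoxy)benzaldehyde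
Conditions: MOMCl, i-Pr2NEt, CH2Cl2, 0 °C to rt
Reagents that add atoms: chloromethyl methyl ether (MOMCl) COCCl
Why: Williamson-type O-alkylation of the phenol should give the acetal that later serves as protecting group and as ortho-directing group.

Step 8
Reactants: 19 2-bromo-4-(methoxymethoxy)benzaldehyde
Product: 20 [2-bromo-4-(methoxymethoxy)phenyl]methanol
Conditions: NaBH4, MeOH, 0 °C
Reagents that add atoms: none
Why: Borohydride reduction of the aldehyde should give the benzylic alcohol and leave aryl bromide and acetal untouched.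

Step 9
Reactants: 20 [2-bromo-4-(methoxymethoxy)phenyl]methanol
Product: 21 2-bromo-1-(bromomethyl)-4-(methoxymethoxy)benzene
Conditions: CBr4, PPh3, CH2Cl2, 0 °C
Reagents that add atoms: carbon tetrabromide BrC(Br)(Br)Br
Why: Appel bromination should convert the primary benzylic alcohol into the bromide under near-neutral conditions that the MOM ether tolerates.

Step 10
Reactants: 17 (4R)-4-benzyl-3-{2-[5-(methoxymethoxy)-2,2-dimethyl-2H-chromen-6-yl]acetyl}-1,3-oxazolidin-2-one; 21 2-bromo-1-(bromomethyl)-4-(methoxymethoxy)benzene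
Product: 23 (4R)-4-benzyl-3-{(2R)-3-[2-bromo-4-(methoxymethoxy)phenyl]-2-[5-(methoxymethoxy)-2,2-dimethyl-2H-chromen-6-yl]propanoyl}-1,3-oxazolidin-2-one, via sodium enolate 22 (not isolated)
Conditions: NaN(SiMe3)2, THF, −78 °C; then 21, −78 to −30 °C
Reagents that add atoms: none
Why: In this Evans asymmetric alkylation the chelated sodium (Z)-enolate should be attacked by the benzylic bromide on the face opposite the C4 benzyl group of the (R)-auxiliary, which sets the new stereocenter (the future C3) as R.

Step 11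
Reactants: 23 (4R)-4-benzyl-3-{(2R)-3-[2-bromo-4-(methoxymethoxy)phenyl]-2-[5-(methoxymethoxy)-2,2-dimethyl-2H-chromen-6-yl]propanoyl}-1,3-oxazolidin-2-one
Product: 24 (2R)-3-[2-bromo-4-(methoxymethoxy)phenyl]-2-[5-(methoxymethoxy)-2,2-dimethyl-2H-chromen-6-yl]propan-1-ol
Conditions: LiBH4, MeOH (2 equiv), THF, 0 °C
Reagents that add atoms: none
Why: Reductive cleavage of the imide by hydride attack at the exocyclic carbonyl should give the primary alcohol and the recoverable auxiliary without epimerising the α-aryl stereocenter, which keeps the R descriptor.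

Step 12
Reactants: 24 (2R)-3-[2-bromo-4-(methoxymethoxy)phenyl]-2-[5-(methoxymethoxy)-2,2-dimethyl-2H-chromen-6-yl]propan-1-ol
Product: 25 (3R)-7-(methoxymethoxy)-3-[5-(methoxymethoxy)-2,2-dimethyl-2H-chromen-6-yl]chromane
Conditions: Pd(OAc)2 (5 mol %), 2-(di-tert-butylphosphino)-1,1′-binaphthyl (6 mol %), Cs2CO3, toluene, 70 °C
Reagents that add atoms: none
Why: Intramolecular palladium-catalysed C–O coupling (Buchwald–Hartwig etherification) of the primary alcohol with the ortho bromide should close six-membered ring C, the bulky phosphine favouring C–O reductive elimination, and the stereocenter is not involved.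

Step 13
Reactants: 25 (3R)-7-(methoxymethoxy)-3-[5-(methoxymethoxy)-2,2-dimethyl-2H-chromen-6-yl]chromane; 26 1-bromo-3-methylbut-2-ene
Product: 28 (3R)-7-(methoxymethoxy)-3-[5-(methoxymethoxy)-2,2-dimethyl-2H-chromen-6-yl]-8-(3-methylbut-2-en-1-yl)chromane, via 8-lithiochromane 27 (not isolated)
Conditions: n-BuLi (1.1 equiv), THF, 0 °C; then CuBr·SMe2 (10 mol %), 26, −78 °C to rt
Reagents that add atoms: none
Why: Directed ortho-metalation should occur at C8, the only position flanked by two oxygen substituents (O1 and the C7 MOM ether), and copper-catalysed SN2 allylation of the aryllithium then installs the prenyl group.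

Step 14
Reactants: 28 (3R)-7-(methoxymethoxy)-3-[5-(methoxymethoxy)-2,2-dimethyl-2H-chromen-6-yl]-8-(3-methylbut-2-en-1-yl)chromane
Product: 29 (3R)-3-(5-hydroxy-2,2-dimethyl-2H-chromen-6-yl)-8-(3-methylbut-2-en-1-yl)chroman-7-ol
Conditions: 3 M aq. HCl, MeOH, 40 °C
Reagents that add atoms: none
Why: Acid-catalysed acetal exchange with methanol should cleave both aryl MOM ethers under conditions mild enough to spare the prenyl group, the chromene and the C3 stereocenter.

Compound list
1 | 2-bromobenzene-1,3-diol (2-bromoresorcinol) | Oc1cccc(O)c1Br | starting material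
2 | 2-bromo-3-(methoxymethoxy)phenol | COCOc1cccc(O)c1Br | intermediate
3 | [2-bromo-3-(methoxymethoxy)phenoxy]trimethylsilane | COCOc1cccc(O[Si](C)(C)C)c1Br | intermediate
4 | lithium 3-(methoxymethoxy)-2-(trimethylsilyl)phenolate | [Li+].[O-]c1cccc(OCOC)c1[Si](C)(C)C | intermediate
5 | 3-(methoxymethoxy)-2-(trimethylsilyl)phenyl trifluoromethanesulfonate | COCOc1cccc(OS(=O)(=O)C(F)(F)F)c1[Si](C)(C)C | intermediate
6 | 3-methylbut-2-enal | CC(C)=CC=O | starting material
7 | 3-(methoxymethoxy)benzyne (1,2-didehydro-3-(methoxymethoxy)benzene) | COCOC1=CC=CC#C1 | intermediate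
8 | 3-(methoxymethoxy)-2-(2-methylprop-1-en-1-yl)-2H-benzo[b]oxete | COCOc1cccc2OC(C=C(C)C)c12 | intermediate
9 | 5-(methoxymethoxy)-6-(3-methylbut-2-en-1-ylidene)cyclohexa-2,4-dien-1-one | COCOC1=CC=CC(=O)C1=CC=C(C)C | intermediate
10 | 5-(methoxymethoxy)-2,2-dimethyl-2H-chromene | COCOc1cccc2OC(C)(C)C=Cc12 | intermediate
11 | [5-(methoxymethoxy)-2,2-dimethyl-2H-chromen-6-yl]lithium | [Li]c1ccc2OC(C)(C)C=Cc2c1OCOC | intermediate
12 | 2-[5-(methoxymethoxy)-2,2-dimethyl-2H-chromen-6-yl]ethan-1-ol | OCCc1ccc2OC(C)(C)C=Cc2c1OCOC | intermediate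
13 | 2-[5-(methoxymethoxy)-2,2-dimethyl-2H-chromen-6-yl]acetaldehyde | O=CCc1ccc2OC(C)(C)C=Cc2c1OCOC | intermediate
14 | 2-[5-(methoxymethoxy)-2,2-dimethyl-2H-chromen-6-yl]acetic acid | OC(=O)Cc1ccc2OC(C)(C)C=Cc2c1OCOC | intermediate
15 | (4R)-4-benzyl-1,3-oxazolidin-2-one | O=C1N[C@H](Cc2ccccc2)CO1 | starting material
16 | 2-[5-(methoxymethoxy)-2,2-dimethyl-2H-chromen-6-yl]acetic 2,2-dimethylpropanoic anhydride | CC(C)(C)C(=O)OC(=O)Cc1ccc2OC(C)(C)C=Cc2c1OCOC | intermediate
17 | (4R)-4-benzyl-3-{2-[5-(methoxymethoxy)-2,2-dimethyl-2H-chromen-6-yl]acetyl}-1,3-oxazolidin-2-one | O=C(Cc1ccc2OC(C)(C)C=Cc2c1OCOC)N1[C@H](Cc2ccccc2)COC1=O | intermediate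
18 | 2-bromo-4-hydroxybenzaldehyde | O=Cc1ccc(O)cc1Br | starting material
19 | 2-bromo-4-(methoxymethoxy)benzaldehyde | O=Cc1ccc(OCOC)cc1Br | intermediate
20 | [2-bromo-4-(methoxymethoxy)phenyl]methanol | OCc1ccc(OCOC)cc1Br | intermediate
21 | 2-bromo-1-(bromomethyl)-4-(methoxymethoxy)benzene | BrCc1ccc(OCOC)cc1Br | intermediate
22 | sodium (Z)-enolate of imide 17 | [Na+].[O-]/C(=C\c1ccc2OC(C)(C)C=Cc2c1OCOC)N1[C@H](Cc2ccccc2)COC1=O | intermediate
23 | (4R)-4-benzyl-3-{(2R)-3-[2-bromo-4-(methoxymethoxy)phenyl]-2-[5-(methoxymethoxy)-2,2-dimethyl-2H-chromen-6-yl]propanoyl}-1,3-oxazolidin-2-one | O=C([C@H](Cc1ccc(OCOC)cc1Br)c1ccc2OC(C)(C)C=Cc2c1OCOC)N1[C@H](Cc2ccccc2)COC1=O | intermediate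
24 | (2R)-3-[2-bromo-4-(methoxymethoxy)phenyl]-2-[5-(methoxymethoxy)-2,2-dimethyl-2H-chromen-6-yl]propan-1-ol | OC[C@@H](c1ccc2OC(C)(C)C=Cc2c1OCOC)Cc1ccc(OCOC)cc1Br | intermediate
25 | (3R)-7-(methoxymethoxy)-3-[5-(methoxymethoxy)-2,2-dimethyl-2H-chromen-6-yl]chromane | COCOc1ccc2c(c1)OC[C@@H](c1ccc3OC(C)(C)C=Cc3c1OCOC)C2 | intermediate
26 | 1-bromo-3-methylbut-2-ene (prenyl bromide) | CC(C)=CCBr | starting material
27 | 8-lithio derivative of chromane 25 | COCOc1ccc2c(c1[Li])OC[C@@H](c1ccc3OC(C)(C)C=Cc3c1OCOC)C2 | intermediate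
28 | (3R)-7-(methoxymethoxy)-3-[5-(methoxymethoxy)-2,2-dimethyl-2H-chromen-6-yl]-8-(3-methylbut-2-en-1-yl)chromane | COCOc1ccc2c(c1CC=C(C)C)OC[C@@H](c1ccc3OC(C)(C)C=Cc3c1OCOC)C2 | intermediate
29 | (3R)-3-(5-hydroxy-2,2-dimethyl-2H-chromen-6-yl)-8-(3-methylbut-2-en-1-yl)chroman-7-ol | CC(C)=CCc1c(O)ccc2c1OC[C@@H](c1ccc3c(c1O)C=CC(C)(C)O3)C2 | target

Total step count: 14. Longest linear sequence: 11 steps (steps 1–6, then 10–14); steps 7–9 form the second branch.

Steps most likely to fail

Step 3. The aryne may be consumed along other paths: ene reaction with the allylic C–H bonds of the enal, capture of the o-quinone methide by a second aryne, or fluoride-induced self-condensation of the enal. The fallback sets out from 5, comes back at 10, and closes the same aryl C4′–O bond by known palladium chemistry. Ipso-iododesilylation of 5 (ICl, CH2Cl2, 0 °C) should give 2-iodo-3-(methoxymethoxy)phenyl trifluoromethanesulfonate F1. Sonogashira coupling at the C–I bond with 2-methylbut-3-yn-2-ol (PdCl2(PPh3)2, CuI, Et3N, rt) should give 2-(3-hydroxy-3-methylbut-1-yn-1-yl)-3-(methoxymethoxy)phenyl trifluoromethanesulfonate F2. Z-selective semihydrogenation (H2, Pd/CaCO3 poisoned with Pb(OAc)2, quinoline, EtOAc) should give 2-[(1Z)-3-hydroxy-3-methylbut-1-en-1-yl]-3-(methoxymethoxy)phenyl trifluoromethanesulfonate F3. Intramolecular etherification of the tertiary alcohol with the aryl triflate (Pd(OAc)2, 2-(di-tert-butylphosphino)-1,1′-binaphthyl, Cs2CO3, toluene, 80 °C) would then give 10.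

Step 13. The base may deprotonate the advanced intermediate elsewhere, at the vinylic or benzylic positions near the ring-B acetal; the latter would erode enantiomeric purity. SN2′ transposition during allylation is a second risk. The fallback sets out from 20, comes back at 28, and installs the prenyl group on the achiral ring-A fragment before the stereocenter exists. Deprotonation of 20 between bromine and the MOM ether (LDA, 2.2 equiv, THF, −78 °C), transmetalation with CuBr·SMe2 and allylation with 26 should give [2-bromo-4-(methoxymethoxy)-3-(3-methylbut-2-en-1-yl)phenyl]methanol F4. Appel bromination as in step 9 should give 2-bromo-1-(bromomethyl)-4-(methoxymethoxy)-3-(3-methylbut-2-en-1-yl)benzene F5. Alkylation of sodium enolate 22 with F5 as in step 10 should give the prenylated (2R)-imide F6. LiBH4 reduction as in step 11 should give the prenylated (2R)-bromo alcohol F7. The palladium-catalysed etherification of step 12, applied to F7, would give 28 directly.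

Step 12. The palladium alkoxide may undergo β-hydride elimination, giving hydrodebromination and alcohol oxidation in place of C–O reductive elimination. The fallback sets out from 24, comes back at 25, and forms the ring by alkylating a phenol. Miyaura borylation of 24 (B2pin2, PdCl2(dppf), KOAc, dioxane, 80 °C) should give the pinacol boronate F8. Oxidation (NaBO3·4H2O, THF/H2O, rt) should give the phenol 2-{(2R)-3-hydroxy-2-[5-(methoxymethoxy)-2,2-dimethyl-2H-chromen-6-yl]propyl}-5-(methoxymethoxy)phenol F9. Mitsunobu cyclisation (PPh3, DIAD, THF, 0 °C) would close ring C to give 25.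

Further compounds
F1 | step 3 | 2-iodo-3-(methoxymethoxy)phenyl trifluoromethanesulfonate | COCOc1cccc(OS(=O)(=O)C(F)(F)F)c1I
F2 | step 3 | 2-(3-hydroxy-3-methylbut-1-yn-1-yl)-3-(methoxymethoxy)phenyl trifluoromethanesulfonate | COCOc1cccc(OS(=O)(=O)C(F)(F)F)c1C#CC(C)(C)O
F3 | step 3 | 2-[(1Z)-3-hydroxy-3-methylbut-1-en-1-yl]-3-(methoxymethoxy)phenyl trifluoromethanesulfonate | COCOc1cccc(OS(=O)(=O)C(F)(F)F)c1/C=C\C(C)(C)O
F4 | step 13 | [2-bromo-4-(methoxymethoxy)-3-(3-methylbut-2-en-1-yl)phenyl]methanol | OCc1ccc(OCOC)c(CC=C(C)C)c1Br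
F5 | step 13 | 2-bromo-1-(bromomethyl)-4-(methoxymethoxy)-3-(3-methylbut-2-en-1-yl)benzene | BrCc1ccc(OCOC)c(CC=C(C)C)c1Br
F6 | step 13 | (4R)-4-benzyl-3-{(2R)-3-[2-bromo-4-(methoxymethoxy)-3-(3-methylbut-2-en-1-yl)phenyl]-2-[5-(methoxymethoxy)-2,2-dimethyl-2H-chromen-6-yl]propanoyl}-1,3-oxazolidin-2-one | O=C([C@H](Cc1ccc(OCOC)c(CC=C(C)C)c1Br)c1ccc2OC(C)(C)C=Cc2c1OCOC)N1[C@H](Cc2ccccc2)COC1=O
F7 | step 13 | (2R)-3-[2-bromo-4-(methoxymethoxy)-3-(3-methylbut-2-en-1-yl)phenyl]-2-[5-(methoxymethoxy)-2,2-dimethyl-2H-chromen-6-yl]propan-1-ol | OC[C@@H](c1ccc2OC(C)(C)C=Cc2c1OCOC)Cc1ccc(OCOC)c(CC=C(C)C)c1Br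
F8 | step 12 | (2R)-2-[5-(methoxymethoxy)-2,2-dimethyl-2H-chromen-6-yl]-3-[4-(methoxymethoxy)-2-(4,4,5,5-tetramethyl-1,3,2-dioxaborolan-2-yl)phenyl]propan-1-ol | OC[C@@H](c1ccc2OC(C)(C)C=Cc2c1OCOC)Cc1ccc(OCOC)cc1B1OC(C)(C)C(C)(C)O1
F9 | step 12 | 2-{(2R)-3-hydroxy-2-[5-(methoxymethoxy)-2,2-dimethyl-2H-chromen-6-yl]propyl}-5-(methoxymethoxy)phenol | OC[C@@H](c1ccc2OC(C)(C)C=Cc2c1OCOC)Cc1ccc(OCOC)cc1O
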